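# Proposed synthesis of 6,8-diprenylkaempferol (24) by benzannulation of ring A

## The problem

6,8-Diprenylkaempferol (24) is a flavonol: a 3-hydroxy-2-(4-hydroxyphenyl)-4-pyranone (ring C, with ring B at C2) fused through C4a–C8a to a benzene ring A that carries no hydrogen. Ring A has oxygen at C5, C7 and C8a and carbon at C4a, C6 and C8, and the substituents at C6 and C8 are prenyl groups. There is no stereocenter and no stereogenic double bond, so nothing has to be controlled or relayed in three dimensions. The task is regiochemical: six substituents must be placed on ring A without the C- versus O-alkylation and mono- versus di-prenylation mixtures that direct prenylation of an electron-rich triol nucleus gives. The fragile parts are the two trisubstituted alkenes, each ortho to a phenol oxygen. Acid turns them into dimethylchromans, electrophilic halogen, peracids and hydrogenation attack them, and the deprotonated 3-hydroxy-4-oxo unit is degraded by oxygen. Protecting groups therefore have to leave under mild acid or fluoride. The feature that opens a short route is the strict alternation O–C–O–C–O–C round ring A. This is the pattern of a resorcinol made from a vinylketene and an ynol ether: the C4a=C8a bond of the pyranone is the vinyl group, C8 the ketene α-carbon, C5 the ketene carbonyl carbon, and C6/C7 the two alkyne carbons. Both prenyl groups can ride in on the two partners, and the 3-oxygenated pyranone is available ready-made in kojic acid (1).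

## Retrosynthesis

**24 ⇒ 23 ⇒ 22.** Only heteroatom–protecting-group bonds are cut: O7–Si, then the two O–CH2OMe bonds at O3 and O4′. The benzannulation necessarily delivers O7 as a silyl ether and C5–OH free, and O3 and O4′ must be masked through organometallic, enolate and ketene chemistry. Acetal ethers are preferred to benzyl (hydrogenolysis would reduce the prenyl groups) and to esters (they would not survive the Grignard and amide-base steps). The acetals are removed first, while the hindered silyl ether in 23 still blocks O7, the phenol flanked by both prenyl groups. Only the chelated, weakly nucleophilic C5–OH is then free next to an alkene during the acid step. The forward reactions need a mild acid and a buffered fluoride.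

**22 ⇒ 12 + 17 (through 18, 19, 20, 21).** Three ring A bonds are cut: C5–C6, C7–C8 and C4a–C5. This removes the whole hexasubstituted ring in one operation and divides the molecule into two pieces of similar size, each carrying one prenyl group. The neighbouring cuts are worse. Cutting the two prenyl C–C bonds leads back to unselective prenylation. Cutting ring C leaves a diprenylated triol that is hard to make and to handle. The precursors are much simpler: 12 is a monocyclic pyranone with an acyclic diazo ketone side chain, and 17 is a seven-carbon siloxyalkyne. The forward reaction must do three things: Wolff shift of the pyranonyl group to give vinylketene 18, polarity-controlled [2+2] addition of 17 to give 19, and electrocyclic opening and reclosure (20, 21) onto C4a.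

**12 ⇒ 10 ⇒ 9 ⇒ 6 + 7 (through 8 and 11).** The C=N2 unit is removed to give ketone 10, whose only enolisable position is the future C8. The C–C bond between the carbinol carbon and the homoprenyl chain is then cut to give aldehyde 6 and bromide 7 (as Grignard reagent 8). Making the diazo ketone from an acid chloride and a higher diazoalkane would require an unstable, non-commercial diazo compound. Activation through the trifluoroacetyl ketone 11 and diazo transfer is the established way to α-alkyl α-diazo ketones. The forward steps ask for chemoselective addition of 8 to the aldehyde in the presence of the pyranone carbonyl, a neutral oxidation, and regioselective enolate acylation.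

**6 ⇒ 5 ⇒ 3 + 4; 3 ⇒ 2 ⇒ 1.** The C2–C1′ biaryl-type bond is cut (Suzuki coupling of bromide 3 with boronic acid 4). The bromine is traced to electrophilic substitution of kojic acid (1) at the only position activated by its enolic hydroxyl. This is preferred to building the pyranone from acyclic pieces because 1 already holds the ring oxygen, the 4-oxo group, the 3-oxygen and a one-carbon handle at the future C8a. Carbon mapping: kojic acid C6 becomes flavone C2, C5–O becomes O3, C2 and C3 become C8a and C4a. The hydroxymethyl carbon becomes the ketone carbon of 10 and finally C5, after it has migrated off C8a in the Wolff step. The forward sequence needs only a selective O-alkylation of the acidic enol (2 to 3) and an oxidation of the primary alcohol (5 to 6).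

**17 ⇒ 14 ⇒ 13 (through 15 and 16).** The O–Si bond and the bond between C1 and C2 of the alkyne are cut: the ynolate 16 is the one-carbon homologue of ester 14. This is preferred to oxidising a terminal alkyne because acid 13 is a commercial six-carbon piece that already contains the prenyl unit with the correct one-carbon spacer. The forward reaction must add the carbenoid to the ester faster than it deprotonates the allylic α-position, and silylate 16 on oxygen.

## Roads not taken

**Alternative 1:** The cut is at the two side-chain alkenes. The forward key step is double cross-metathesis of the 6,8-diallyl flavonol diacetate A2 with excess 2-methylbut-2-ene (A3) under a ruthenium alkylidene catalyst, giving the diprenyl compound A1. Cross-metathesis of allylarenes with A3 is among the most dependable ways to make aryl prenyl groups. The allyl groups reach ring A by aromatic Claisen rearrangements of defined regiochemistry, and every step has direct precedent on flavonoids. The weak points are strategic: the key step builds no ring, so the whole flavonol core must be assembled linearly beforehand. Two allyl groups require allylation and rearrangement near 200 °C, possibly in two rounds, and acetate and acetal removal still ends with the same acid treatment next to prenyl groups. In predictability this road is at least as good as the chosen one, and probably better at its key step. The chosen plan sets against it convergence (ring A made with all six substituents in one step from two prepared halves), a longest line of ten steps under neutral conditions up to the deprotection, and the option of different C6 and C8 groups from the two partners.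

**Alternative 2:** The cut is the C4a–C8a bond of ring A. In the forward direction a magnesium alkoxide templates a Claisen condensation of the open-chain tetraketo ester A5, giving the acylated diprenyl triol A4, which would then be cyclodehydrated to ring C. The merits are biomimetic logic and a symmetrical ring A in A4, so ring C closure has no regiochemical issue. For this target the weak points dominate. A5 carries five carbonyl groups and two C-prenylated methines, and must be built by iterated acylations of tautomeric, retro-Claisen-prone intermediates. Its folding can also follow aldol or O-acylation (pyranone) modes, and doubly α-alkylated polyketone chains are poor substrates for the desired Claisen mode. Compared with the chosen plan it is longer and its key step lacks close precedent. Its only advantage is that it avoids photochemistry.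

**Alternative 3:** The cut is ring C, at C4–C4a and O1–C2. Neat heating of 2,4-diprenylphloroglucinol (A7) with the α-siloxy β-ketoester A8 would give the flavonol bis-silyl ether A6 directly. This is the shortest road by far: perhaps half the step count of the chosen plan. The only free ring carbon of A7 lies between two equivalent hydroxyls, so there is no regiochemical question. If the annulation worked, it would be the better synthesis. The doubts are specific to this target. Thermal chromone annulations of this kind need temperatures well above 200 °C. At that temperature ortho-prenylphenols cyclise to chromans, coumarin formation competes, and silyl groups migrate among free phenols. A7 itself comes from an unselective C-prenylation and is air-sensitive. The chosen plan sets against the brevity that no step exceeds about 80 °C and that the prenyl groups meet acid only once, with O7 blocked.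

Key step: step 10

Remark: [4-(methoxymethoxy)phenyl]boronic acid (4) is taken as a purchasable building block. Pyranone intermediates are numbered with the aryl group at C2 (kojic acid C6), and flavone numbering is used from 21 on.

## Route

Step 1
Reactants: 1 kojic acid (5-hydroxy-2-(hydroxymethyl)-4H-pyran-4-one)
Product: 2 2-bromo-3-hydroxy-6-(hydroxymethyl)-4H-pyran-4-one (6-bromokojic acid)
Conditions: NBS, MeCN, 0 °C → rt
Reagents that add atoms: N-bromosuccinimide, O=C1CCC(=O)N1Br
Why: Electrophilic bromination of the enol; the 5-hydroxyl of kojic acid activates only the adjacent ring carbon next to the ring oxygen, the site of its Mannich and hydroxymethylation reactions, so one equivalent of NBS should give the monobromide.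

Step 2
Reactants: 2 2-bromo-3-hydroxy-6-(hydroxymethyl)-4H-pyran-4-one
Product: 3 2-bromo-6-(hydroxymethyl)-3-(methoxymethoxy)-4H-pyran-4-one
Conditions: MOMCl (1.1 equiv), K2CO3, acetone, 0 °C → rt
Reagents that add atoms: chloromethyl methyl ether, COCCl
Why: Williamson-type O-alkylation; carbonate deprotonates only the acidic enolic hydroxyl (pKa about 8) and not the primary alcohol, as in the routine selective 5-O-benzylation of kojic acid.

Step 3
Reactants: 3 2-bromo-6-(hydroxymethyl)-3-(methoxymethoxy)-4H-pyran-4-one, 4 [4-(methoxymethoxy)phenyl]boronic acid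
Product: 5 6-(hydroxymethyl)-3-(methoxymethoxy)-2-[4-(methoxymethoxy)phenyl]-4H-pyran-4-one
Conditions: Pd(dppf)Cl2 (cat.), K2CO3, 1,4-dioxane/H2O, 80 °C
Reagents that add atoms: none
Why: Suzuki–Miyaura coupling; the C–Br bond of 3 is that of a vinylogous acyl bromide and should undergo oxidative addition readily, and the acetal ethers and free primary alcohol tolerate aqueous carbonate.

Step 4
Reactants: 5 6-(hydroxymethyl)-3-(methoxymethoxy)-2-[4-(methoxymethoxy)phenyl]-4H-pyran-4-one
Product: 6 5-(methoxymethoxy)-6-[4-(methoxymethoxy)phenyl]-4-oxo-4H-pyran-2-carbaldehyde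
Conditions: Dess–Martin periodinane, CH2Cl2, 0 °C → rt
Reagents that add atoms: none
Why: Dess–Martin oxidation of a primary alcohol to the aldehyde under nearly neutral conditions, which leave the acetal ethers and the pyranone untouched.

Step 5
Reactants: 6 5-(methoxymethoxy)-6-[4-(methoxymethoxy)phenyl]-4-oxo-4H-pyran-2-carbaldehyde, 7 5-bromo-2-methylpent-2-ene
Product: 9 6-(1-hydroxy-5-methylhex-4-enyl)-3-(methoxymethoxy)-2-[4-(methoxymethoxy)phenyl]-4H-pyran-4-one (racemic), via (4-methylpent-3-enyl)magnesium bromide 8 (not isolated)
Conditions: 7, Mg, THF, rt; then 6, THF, −78 °C; aq NH4Cl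
Reagents that add atoms: none
Why: Grignard 1,2-addition; at −78 °C the aldehyde should be far more electrophilic than the vinylogous ester carbonyl of the pyranone, and the new carbinol stereocenter is formed racemic and removed in step 6.

Step 6
Reactants: 9 6-(1-hydroxy-5-methylhex-4-enyl)-3-(methoxymethoxy)-2-[4-(methoxymethoxy)phenyl]-4H-pyran-4-one
Product: 10 3-(methoxymethoxy)-2-[4-(methoxymethoxy)phenyl]-6-(5-methylhex-4-enoyl)-4H-pyran-4-one
Conditions: Dess–Martin periodinane, CH2Cl2, rt
Reagents that add atoms: none
Why: Dess–Martin oxidation of the secondary alcohol to the ketone; the trisubstituted alkene and the acetal ethers are inert to the periodinane.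

Step 7
Reactants: 10 3-(methoxymethoxy)-2-[4-(methoxymethoxy)phenyl]-6-(5-methylhex-4-enoyl)-4H-pyran-4-one
Product: 12 6-(2-diazo-5-methylhex-4-enoyl)-3-(methoxymethoxy)-2-[4-(methoxymethoxy)phenyl]-4H-pyran-4-one, via trifluoroacetyl ketone 11 (not isolated)
Conditions: LiN(SiMe3)2, THF, −78 °C; CF3CO2CH2CF3; 5% aq HCl work-up; then MsN3, Et3N, H2O, MeCN, rt
Reagents that add atoms: methanesulfonyl azide, CS(=O)(=O)N=[N+]=[N-]
Why: Detrifluoroacetylative diazo transfer; the enolate of 10 (its only enolisable site is the CH2 next to the ketone) is C-acylated to 11, whose activated methine takes the diazo group from the sulfonyl azide with loss of the trifluoroacetyl group, the standard access to α-alkyl α-diazo ketones that direct Regitz transfer cannot reach.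

Step 8
Reactants: 13 4-methylpent-3-enoic acid
Product: 14 methyl 4-methylpent-3-enoate
Conditions: MeI, K2CO3, DMF, rt
Reagents that add atoms: iodomethane, CI
Why: SN2 alkylation of the carboxylate; basic conditions are chosen because acid-catalysed esterification would lactonise this β,γ-unsaturated acid through the tertiary cation.

Step 9
Reactants: 14 methyl 4-methylpent-3-enoate
Product: 17 triisopropyl[(5-methylhex-4-en-1-yn-1-yl)oxy]silane, via lithium dibromoenolate 15 (not isolated), via lithium ynolate 16 (not isolated)
Conditions: CH2Br2, lithium 2,2,6,6-tetramethylpiperidide, THF, −78 °C; 14; LiN(SiMe3)2; n-BuLi, −78 °C → rt; then i-Pr3SiCl, −78 °C → rt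
Reagents that add atoms: dibromomethane, BrCBr; chlorotriisopropylsilane, CC(C)[Si](Cl)(C(C)C)C(C)C
Why: Kowalski ester homologation stopped at the ynolate; dibromomethyllithium adds to the ester, the dibromo ketone is held as enolate 15, bromine–lithium exchange and 1,2-shift give ynolate 16, and the bulky silyl chloride silylates oxygen, the established route to triisopropylsiloxyalkynes.

Step 10
Reactants: 12 6-(2-diazo-5-methylhex-4-enoyl)-3-(methoxymethoxy)-2-[4-(methoxymethoxy)phenyl]-4H-pyran-4-one, 17 triisopropyl[(5-methylhex-4-en-1-yn-1-yl)oxy]silane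
Product: 22 5-hydroxy-3-(methoxymethoxy)-2-[4-(methoxymethoxy)phenyl]-6,8-bis(3-methylbut-2-enyl)-7-(triisopropylsilyloxy)-4H-chromen-4-one, via vinylketene 18 (not isolated), via vinylcyclobutenone 19 (not isolated), via dienylketene 20 (not isolated), via cyclohexadienone 21 (not isolated)
Conditions: 17 (1.5 equiv), hν (LEDs, 400–450 nm), degassed ClCH2CH2Cl, rt; then 80 °C
Reagents that add atoms: none
Why: This is the Danheiser benzannulation in its diazo ketone form, a known reaction of aryl and heteroaryl α-diazo ketones with siloxyalkynes. Light at the long-wavelength diazo band expels N2 from 12 with concerted 1,2-shift of the pyranonyl group (Wolff rearrangement) to give vinylketene 18, whose vinyl unit is the C8a=C4a bond of the pyranone. The electron-rich alkyne 17 adds across the ketene C=C in a [2+2] cycloaddition whose regiochemistry is fixed by polarity: the nucleophilic, prenyl-bearing alkyne carbon bonds to the ketene carbonyl carbon (C5–C6) and the silyloxy carbon to the ketene α-carbon (C7–C8), giving cyclobutenone 19. On warming, 19 opens by four-electron conrotatory cleavage of the C5–C8 bond to dienylketene 20, and ring A closes by six-electron disrotatory electrocyclisation of the ketene carbon onto C4a, the nucleophilic α-position of the pyranone, forming C4a–C5 and a six-membered carbocycle. Tautomerisation of cyclohexadienone 21 gives the hydrogen-bonded C5 phenol; the quaternary carbon of 19 and C4a–H of 21 are transient stereocenters that are erased, so 22 has none. The selectivities needed are Wolff shift over 1,2-hydrogen shift from the prenyl CH2 (favoured by direct photolysis of the diazo ketone) and excitation of the diazo chromophore alone (400–450 nm should lie beyond the absorption of the 3-alkoxy-2-arylpyranone and of 22). Closure can occur only at C4a because the other neighbour of C8a is the ring oxygen.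

Step 11
Reactants: 22 5-hydroxy-3-(methoxymethoxy)-2-[4-(methoxymethoxy)phenyl]-6,8-bis(3-methylbut-2-enyl)-7-(triisopropylsilyloxy)-4H-chromen-4-one
Product: 23 3,5-dihydroxy-2-(4-hydroxyphenyl)-6,8-bis(3-methylbut-2-enyl)-7-(triisopropylsilyloxy)-4H-chromen-4-one
Conditions: 3 M aq HCl, MeOH/THF, 45 °C
Reagents that add atoms: none
Why: Acid-catalysed acetal exchange with methanol, the usual way acetal ethers are removed from prenylated flavonoids; the aryl silyl ether flanked by two ortho substituents should solvolyse slowly, so O7 stays blocked and only the chelated C5–OH is free beside a prenyl group.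

Step 12
Reactants: 23 3,5-dihydroxy-2-(4-hydroxyphenyl)-6,8-bis(3-methylbut-2-enyl)-7-(triisopropylsilyloxy)-4H-chromen-4-one
Product: 24 6,8-diprenylkaempferol (3,5,7-trihydroxy-2-(4-hydroxyphenyl)-6,8-bis(3-methylbut-2-enyl)-4H-chromen-4-one)
Conditions: Bu4NF, AcOH, THF, 0 °C, under argon
Reagents that add atoms: none
Why: Fluoride desilylation driven by Si–F bond formation; acetic acid buffers the phenoxides so that the flavonol anion is not exposed to base and air, and the prenyl groups are inert.

## Compound list

1 | kojic acid, 5-hydroxy-2-(hydroxymethyl)-4H-pyran-4-one | O=c1cc(CO)occ1O | starting material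
2 | 2-bromo-3-hydroxy-6-(hydroxymethyl)-4H-pyran-4-one (6-bromokojic acid) | O=c1cc(CO)oc(Br)c1O | intermediate
3 | 2-bromo-6-(hydroxymethyl)-3-(methoxymethoxy)-4H-pyran-4-one | COCOc1c(Br)oc(CO)cc1=O | intermediate
4 | [4-(methoxymethoxy)phenyl]boronic acid | COCOc1ccc(B(O)O)cc1 | starting material
5 | 6-(hydroxymethyl)-3-(methoxymethoxy)-2-[4-(methoxymethoxy)phenyl]-4H-pyran-4-one | COCOc1ccc(-c2oc(CO)cc(=O)c2OCOC)cc1 | intermediate
6 | 5-(methoxymethoxy)-6-[4-(methoxymethoxy)phenyl]-4-oxo-4H-pyran-2-carbaldehyde | COCOc1ccc(-c2oc(C=O)cc(=O)c2OCOC)cc1 | intermediate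
7 | 5-bromo-2-methylpent-2-ene | CC(C)=CCCBr | starting material
8 | (4-methylpent-3-enyl)magnesium bromide | CC(C)=CCC[Mg]Br | intermediate
9 | 6-(1-hydroxy-5-methylhex-4-enyl)-3-(methoxymethoxy)-2-[4-(methoxymethoxy)phenyl]-4H-pyran-4-one (racemic) | CC(C)=CCCC(O)c1cc(=O)c(OCOC)c(-c2ccc(OCOC)cc2)o1 | intermediate
10 | 3-(methoxymethoxy)-2-[4-(methoxymethoxy)phenyl]-6-(5-methylhex-4-enoyl)-4H-pyran-4-one | CC(C)=CCCC(=O)c1cc(=O)c(OCOC)c(-c2ccc(OCOC)cc2)o1 | intermediate
11 | 3-(methoxymethoxy)-2-[4-(methoxymethoxy)phenyl]-6-[5-methyl-2-(trifluoroacetyl)hex-4-enoyl]-4H-pyran-4-one (racemic, enolisable) | CC(C)=CCC(C(=O)C(F)(F)F)C(=O)c1cc(=O)c(OCOC)c(-c2ccc(OCOC)cc2)o1 | intermediate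
12 | 6-(2-diazo-5-methylhex-4-enoyl)-3-(methoxymethoxy)-2-[4-(methoxymethoxy)phenyl]-4H-pyran-4-one | CC(C)=CCC(=[N+]=[N-])C(=O)c1cc(=O)c(OCOC)c(-c2ccc(OCOC)cc2)o1 | intermediate
13 | 4-methylpent-3-enoic acid | CC(C)=CCC(=O)O | starting material
14 | methyl 4-methylpent-3-enoate | CC(C)=CCC(=O)OC | intermediate
15 | lithium 1,1-dibromo-5-methylhexa-1,4-dien-2-olate | CC(C)=CCC([O-])=C(Br)Br.[Li+] | intermediate
16 | lithium 5-methylhex-4-en-1-yn-1-olate | CC(C)=CCC#C[O-].[Li+] | intermediate
17 | triisopropyl[(5-methylhex-4-en-1-yn-1-yl)oxy]silane | CC(C)=CCC#CO[Si](C(C)C)(C(C)C)C(C)C | intermediate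
18 | 3-(methoxymethoxy)-2-[4-(methoxymethoxy)phenyl]-6-(5-methyl-1-oxohexa-1,4-dien-2-yl)-4H-pyran-4-one (vinylketene) | CC(C)=CCC(=C=O)c1cc(=O)c(OCOC)c(-c2ccc(OCOC)cc2)o1 | intermediate
19 | 6-[1,3-bis(3-methylbut-2-enyl)-4-oxo-2-(triisopropylsilyloxy)cyclobut-2-en-1-yl]-3-(methoxymethoxy)-2-[4-(methoxymethoxy)phenyl]-4H-pyran-4-one (racemic) | O=C1C(CC=C(C)C)=C(O[Si](C(C)C)(C(C)C)C(C)C)C1(CC=C(C)C)c2cc(=O)c(OCOC)c(-c3ccc(OCOC)cc3)o2 | intermediate
20 | 4-{5-(methoxymethoxy)-6-[4-(methoxymethoxy)phenyl]-4-oxo-4H-pyran-2-yl}-2,4-bis(3-methylbut-2-enyl)-3-(triisopropylsilyloxy)buta-1,3-dien-1-one (pyranyl group cis to C2 across C3=C4) | O=C=C(CC=C(C)C)/C(O[Si](C(C)C)(C(C)C)C(C)C)=C(/CC=C(C)C)c1cc(=O)c(OCOC)c(-c2ccc(OCOC)cc2)o1 | intermediate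
21 | 3-(methoxymethoxy)-2-[4-(methoxymethoxy)phenyl]-6,8-bis(3-methylbut-2-enyl)-7-(triisopropylsilyloxy)-4aH-chromene-4,5-dione (racemic) | O=C1C(CC=C(C)C)=C(O[Si](C(C)C)(C(C)C)C(C)C)C(CC=C(C)C)=C2OC(c3ccc(OCOC)cc3)=C(OCOC)C(=O)C12 | intermediate
22 | 5-hydroxy-3-(methoxymethoxy)-2-[4-(methoxymethoxy)phenyl]-6,8-bis(3-methylbut-2-enyl)-7-(triisopropylsilyloxy)-4H-chromen-4-one | CC(C)=CCc1c(O[Si](C(C)C)(C(C)C)C(C)C)c(CC=C(C)C)c2oc(-c3ccc(OCOC)cc3)c(OCOC)c(=O)c2c1O | intermediate
23 | 3,5-dihydroxy-2-(4-hydroxyphenyl)-6,8-bis(3-methylbut-2-enyl)-7-(triisopropylsilyloxy)-4H-chromen-4-one | CC(C)=CCc1c(O[Si](C(C)C)(C(C)C)C(C)C)c(CC=C(C)C)c2oc(-c3ccc(O)cc3)c(O)c(=O)c2c1O | intermediate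
24 | 6,8-diprenylkaempferol, 3,5,7-trihydroxy-2-(4-hydroxyphenyl)-6,8-bis(3-methylbut-2-enyl)-4H-chromen-4-one | CC(C)=CCc1c(O)c(CC=C(C)C)c2oc(-c3ccc(O)cc3)c(O)c(=O)c2c1O | target

## Step count and risk

Total: 12 steps. Longest linear sequence: 10 steps (1–7, 10, 11, 12); the siloxyalkyne branch is 2 steps (8, 9).

**Step 10 (key step).** The most likely failure is a 1,2-hydrogen shift from the prenyl CH2 to the carbene carbon, giving a dienone, in competition with the Wolff shift. Photochemical degradation of the pyranone or flavone chromophore, and acylation of the product phenol by unreacted ketene, are secondary risks.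
Fallback: this reaches the same ketene from an isomeric diazo ketone whose carbene carbon has no adjacent C–H. It sets out from 5 and rejoins the route at 18, and so at 22. Alcohol 5 is converted (MeSO2Cl, Et3N; then LiCl) into 6-(chloromethyl)-3-(methoxymethoxy)-2-[4-(methoxymethoxy)phenyl]-4H-pyran-4-one F1. Zn in AcOH reduces this to 3-(methoxymethoxy)-2-[4-(methoxymethoxy)phenyl]-6-methyl-4H-pyran-4-one F2. Lateral deprotonation of the vinylogously acidic methyl group (LiN(SiMe3)2, 2 equiv) and Claisen acylation with ester 14 should give 3-(methoxymethoxy)-2-[4-(methoxymethoxy)phenyl]-6-(5-methyl-2-oxohex-4-enyl)-4H-pyran-4-one F3. Direct Regitz diazo transfer (4-acetamidobenzenesulfonyl azide, Et3N, MeCN) at the doubly activated methylene gives 6-(1-diazo-5-methyl-2-oxohex-4-enyl)-3-(methoxymethoxy)-2-[4-(methoxymethoxy)phenyl]-4H-pyran-4-one F4. Photolysis of F4 with 17 proceeds by Wolff shift of the 3-methylbut-2-enyl group and should give ketene 18, which continues to 22 as in step 10. This path also bypasses steps 4–7.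

**Step 11.** Protonation of a prenyl alkene may be followed by capture by the C5 hydroxyl (chroman formation) or by methanol or water. Partial loss of the silyl ether would be harmless.
Fallback: this masks the last free phenol and replaces the protic acid. It sets out from 22 and returns at 23. Acetylation (Ac2O, DMAP, pyridine) gives 3-(methoxymethoxy)-2-[4-(methoxymethoxy)phenyl]-6,8-bis(3-methylbut-2-enyl)-4-oxo-7-(triisopropylsilyloxy)-4H-chromen-5-yl acetate F5. Aprotic acetal cleavage with Me3SiOTf and 2,2′-bipyridyl in MeCN at 0 °C, then water, gives 3-hydroxy-2-(4-hydroxyphenyl)-6,8-bis(3-methylbut-2-enyl)-4-oxo-7-(triisopropylsilyloxy)-4H-chromen-5-yl acetate F6. Brief K2CO3/MeOH at 0 °C under argon removes the acetate to give 23.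

**Step 9.** Dibromomethyllithium may deprotonate the allylic α-position of 14 instead of adding to the ester, with dienolate formation and alkene migration. The siloxyalkyne may also hydrolyse on silica.
Fallback: this makes the ynolate by oxidation of an acetylide. It sets out from 14 and returns at 16, and so at 17. Reduction with i-Bu2AlH at −78 °C gives 4-methylpent-3-enal F7. Corey–Fuchs olefination (CBr4, PPh3) gives 1,1-dibromo-5-methylhexa-1,4-diene F8. n-BuLi (2 equiv) and protonation give 5-methylhex-4-en-1-yne F9. Its lithium acetylide (LiN(SiMe3)2) is oxidised with LiOOt-Bu to ynolate 16, which is silylated with i-Pr3SiOTf to give 17.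

**Step 5.** The Grignard reagent may add to the pyranone, by conjugate addition or at the C4 carbonyl, and hydrated aldehyde may consume reagent.
Fallback: this replaces the hard nucleophile by a palladium-catalysed acylation. It sets out from 6 and returns at 10, so step 6 is not needed. Pinnick oxidation (NaClO2, NaH2PO4, 2-methylbut-2-ene) gives 5-(methoxymethoxy)-6-[4-(methoxymethoxy)phenyl]-4-oxo-4H-pyran-2-carboxylic acid F10. 1-Chloro-N,N,2-trimethylprop-1-en-1-amine converts this under neutral conditions into 5-(methoxymethoxy)-6-[4-(methoxymethoxy)phenyl]-4-oxo-4H-pyran-2-carbonyl chloride F11. Negishi acylation with (4-methylpent-3-enyl)zinc bromide F12 (from 7, Zn, LiCl) under Pd(PPh3)4 (zerovalent palladium) gives ketone 10.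

## Further compounds

F1 | step 10 | 6-(chloromethyl)-3-(methoxymethoxy)-2-[4-(methoxymethoxy)phenyl]-4H-pyran-4-one | COCOc1ccc(-c2oc(CCl)cc(=O)c2OCOC)cc1
F2 | step 10 | 3-(methoxymethoxy)-2-[4-(methoxymethoxy)phenyl]-6-methyl-4H-pyran-4-one | COCOc1ccc(-c2oc(C)cc(=O)c2OCOC)cc1
F3 | step 10 | 3-(methoxymethoxy)-2-[4-(methoxymethoxy)phenyl]-6-(5-methyl-2-oxohex-4-enyl)-4H-pyran-4-one | CC(C)=CCC(=O)Cc1cc(=O)c(OCOC)c(-c2ccc(OCOC)cc2)o1
F4 | step 10 | 6-(1-diazo-5-methyl-2-oxohex-4-enyl)-3-(methoxymethoxy)-2-[4-(methoxymethoxy)phenyl]-4H-pyran-4-one | CC(C)=CCC(=O)C(=[N+]=[N-])c1cc(=O)c(OCOC)c(-c2ccc(OCOC)cc2)o1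
F5 | step 11 | 3-(methoxymethoxy)-2-[4-(methoxymethoxy)phenyl]-6,8-bis(3-methylbut-2-enyl)-4-oxo-7-(triisopropylsilyloxy)-4H-chromen-5-yl acetate | CC(C)=CCc1c(O[Si](C(C)C)(C(C)C)C(C)C)c(CC=C(C)C)c2oc(-c3ccc(OCOC)cc3)c(OCOC)c(=O)c2c1OC(C)=O
F6 | step 11 | 3-hydroxy-2-(4-hydroxyphenyl)-6,8-bis(3-methylbut-2-enyl)-4-oxo-7-(triisopropylsilyloxy)-4H-chromen-5-yl acetate | CC(C)=CCc1c(O[Si](C(C)C)(C(C)C)C(C)C)c(CC=C(C)C)c2oc(-c3ccc(O)cc3)c(O)c(=O)c2c1OC(C)=O
F7 | step 9 | 4-methylpent-3-enal | CC(C)=CCC=O
F8 | step 9 | 1,1-dibromo-5-methylhexa-1,4-diene | CC(C)=CCC=C(Br)Br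
F9 | step 9 | 5-methylhex-4-en-1-yne | CC(C)=CCC#C
F10 | step 5 | 5-(methoxymethoxy)-6-[4-(methoxymethoxy)phenyl]-4-oxo-4H-pyran-2-carboxylic acid | COCOc1ccc(-c2oc(C(=O)O)cc(=O)c2OCOC)cc1
F11 | step 5 | 5-(methoxymethoxy)-6-[4-(methoxymethoxy)phenyl]-4-oxo-4H-pyran-2-carbonyl chloride | COCOc1ccc(-c2oc(C(Cl)=O)cc(=O)c2OCOC)cc1
F12 | step 5 | (4-methylpent-3-enyl)zinc bromide | CC(C)=CCC[Zn]Br
A1 | alternative 1 | 3-(methoxymethoxy)-2-[4-(methoxymethoxy)phenyl]-6,8-bis(3-methylbut-2-enyl)-4-oxo-4H-chromene-5,7-diyl diacetate | CC(C)=CCc1c(OC(C)=O)c(CC=C(C)C)c2oc(-c3ccc(OCOC)cc3)c(OCOC)c(=O)c2c1OC(C)=O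
A2 | alternative 1 | 3-(methoxymethoxy)-2-[4-(methoxymethoxy)phenyl]-4-oxo-6,8-bis(prop-2-enyl)-4H-chromene-5,7-diyl diacetate | C=CCc1c(OC(C)=O)c(CC=C)c2oc(-c3ccc(OCOC)cc3)c(OCOC)c(=O)c2c1OC(C)=O
A3 | alternative 1 | 2-methylbut-2-ene | CC=C(C)C
A4 | alternative 2 | 2-(methoxymethoxy)-3-[4-(methoxymethoxy)phenyl]-1-[2,4,6-trihydroxy-3,5-bis(3-methylbut-2-enyl)phenyl]propane-1,3-dione (racemic, enolisable) | CC(C)=CCc1c(O)c(CC=C(C)C)c(O)c(C(=O)C(OCOC)C(=O)c2ccc(OCOC)cc2)c1O
A5 | alternative 2 | methyl 8-(methoxymethoxy)-9-[4-(methoxymethoxy)phenyl]-2,4-bis(3-methylbut-2-enyl)-3,5,7,9-tetraoxononanoate (stereoisomer and tautomer mixture) | COC(=O)C(CC=C(C)C)C(=O)C(CC=C(C)C)C(=O)CC(=O)C(OCOC)C(=O)c1ccc(OCOC)cc1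
A6 | alternative 3 | 3-(tert-butyldimethylsilyloxy)-2-[4-(tert-butyldimethylsilyloxy)phenyl]-5,7-dihydroxy-6,8-bis(3-methylbut-2-enyl)-4H-chromen-4-one | CC(C)=CCc1c(O)c(CC=C(C)C)c2oc(-c3ccc(O[Si](C)(C)C(C)(C)C)cc3)c(O[Si](C)(C)C(C)(C)C)c(=O)c2c1O
A7 | alternative 3 | 2,4-bis(3-methylbut-2-enyl)benzene-1,3,5-triol | CC(C)=CCc1c(O)cc(O)c(CC=C(C)C)c1O
A8 | alternative 3 | ethyl 2-(tert-butyldimethylsilyloxy)-3-[4-(tert-butyldimethylsilyloxy)phenyl]-3-oxopropanoate (racemic) | CCOC(=O)C(O[Si](C)(C)C(C)(C)C)C(=O)c1ccc(O[Si](C)(C)C(C)(C)C)cc1
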